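The readings come from a simulation for substances that don't exist; noise was put on by code.

I treat the stop in these runs as a race for the starting material: one catalytic loss proportional to catalyst and to starting material, and one catalyst-free loss proportional to starting material squared.

| flask | starting material | free catalyst | product | time |
|---|---|---|---|---|
| red | 0.150 M | 0.0150 M |  |  |
| amber | 0.150 M | 0.0150 M | 0.0450 M |  |
| blue | 0.150 M | 0.00750 M |  |  |
| teal | 0.450 M | 0.0150 M |  | 21 h |

| run | time / h | [product] / M |
|---|---|---|
| red run | 0.84 | 0.0352 |
| red run | 1.3 | 0.0515 |
| red run | 2.1 | 0.0679 |
| red run | 3.3 | 0.0813 |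
| red run | 5.3 | 0.0905 |
| red run | 8.4 | 0.0958 |
| red run | 13 | 0.0987 |
| red run | 21 | 0.1004 |
| amber run | 0.84 | 0.0804 |
| amber run | 1.3 | 0.0955 |
| amber run | 2.1 | 0.1124 |
| amber run | 3.3 | 0.1271 |
| amber run | 5.3 | 0.1351 |
| amber run | 8.4 | 0.1410 |
| amber run | 13 | 0.1439 |
| amber run | 21 | 0.1459 |
| blue run | 0.84 | 0.0195 |
| blue run | 1.3 | 0.0302 |
| blue run | 2.1 | 0.0426 |
| blue run | 3.3 | 0.0546 |
| blue run | 5.3 | 0.0658 |
| blue run | 8.4 | 0.0726 |
| blue run | 13 | 0.0760 |
| blue run | 21 | 0.0786 |

(readings scatter by 4 × 10⁻⁴ M)

* the exponent of [free catalyst] in the starting rate at the charge of the red run (at the point where two percent of the starting material have become product)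
* product in the teal run at 21 h, as a share of the starting material charged

- Overall: starting material -> product, with free catalyst as catalyst.
- Constant volume, constant temperature.
- Readings of a species count what is bound in complexes too.
- An order is taken over about fifteen percent of the charge, up and down.

In amber the last reading less its charge is 0.101 M, close to red's 0.1004 M, so I give added product no part in the rate. In my assumed race, the share of lost starting material that becomes product (the selectivity) is a/(a + S), where S is the starting material left. Integrating this over the whole charge gives final product = a·ln(1 + charge/a). I take red's last reading, 66.9% of its charge, as its final share, and solving gives a = 0.134 M. This is the balance concentration, the level of starting material at which the two losses run equally fast. In my race it scales with catalyst, and teal has red's catalyst, so teal keeps the same value and I commit to a final share of 43.8%. My race takes the catalyst order as 1 by assumption, not from a reckoning.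

The forecast gives an order of 0.95 and a share of 44%, close to mine but on another ground: “The stall near 67% must therefore be catalyst death.”

The flask gives an order of 0.62 and a teal share of 38.7% at 21 h.

active catalyst + starting material ⇌ catalyst-substrate complex, settled at all times (111.0 L mol⁻¹); catalyst-substrate complex + starting material ⇌ doubly bound catalyst, settled at all times (4.830 L mol⁻¹); doubly bound catalyst → product + catalyst-substrate complex (12.60 h⁻¹); 2 starting material → homo dimer (1.966 L mol⁻¹ h⁻¹); free catalyst → active catalyst (5.364 h⁻¹) Treating the step from free catalyst to active catalyst as instantaneous moves the readings by 17 times the scatter (root mean square). In teal, the balance concentration gives a final 0.197 M of product in my race, more than the flask's 0.174 M at 21 h. Blue is charged with half of red's free catalyst, so in my race its balance concentration is 0.0668 M and its final product 0.0786 M; blue's reading at 21 h is 0.0786 M.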